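Begin at early times, where the target curve is still nearly straight: its slope, taken per loading of free enzyme, is a reading of how fast the enzyme makes target.

| setting | east | south-west | Saturday's | Wednesday's | Friday's | Thursday's |
|---|---|---|---|---|---|---|
| substrate | 0.067 M | 0.067 M | 0.067 M | 0.067 M | 0.067 M | 0.067 M |
| free enzyme | 0.014 mol% | 0.022 mol% | 0.01 mol% | 0.01 mol% | 0.01 mol% | 0.01 mol% |
| temperature | −8 °C | 27 °C | 17 °C | 37 °C | 57 °C | −3 °C |
| remark | run made earlier | run made earlier |  |  |  |  |
| time |  |  | 12 h | 12 h | 12 h | 12 h |

| run | time / h | target / % | substrate / % |
|---|---|---|---|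
| east | 3.00 | 0.7 | 99.2 |
| east | 8.00 | 2.3 | 97.6 |
| east | 15.0 | 3.7 | 95.7 |
| east | 30.0 | 6.1 | 91.6 |
| south-west | 1.33 | 4.6 | 91.1 |
| south-west | 2.50 | 8.0 | 83.8 |
| south-west | 3.00 | 9.2 | 81.8 |
| south-west | 5.00 | 13.1 | 69.1 |

(readings scatter by 0.3 percentage points)

1. the flask that comes out highest in amount of target, in percent of the substrate charged, or "all alike" when all lie within 1.5 percentage points (Saturday's / Wednesday's / Friday's / Thursday's / all alike)
2. target at the end, in percent of the substrate charged, Saturday's
3. target at the end, in percent of the substrate charged, Wednesday's
4. target at the end, in percent of the substrate charged, Friday's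
5. target at the end, in percent of the substrate charged, Thursday's



As a simplification, write two first-order constants for a fixed loading. The making constant m sends substrate to target, and the side constant s removes substrate without target appearing. Integrate d[target]/dt = m[substrate], with [substrate] decaying at m + s and loss of target neglected: target, as a part of the charge, is m/(m + s) times the part consumed, 1 − exp(−(m + s)t).

Read the south-west slope from its first reading, 0.0346 /h, and the east slope from its second, 0.00287 /h. Per loading, they differ by a factor of 7.66 across the temperature gap between the two runs. What is missing from substrate plus target, per hour, reads 0.0323 /h at the first south-west reading and 7.67 × 10⁻⁴ /h at the last east reading. Assume s ignores the loading, and carry both factors on to Wednesday's, raised to the power 0.286, the fraction of that gap still to go. This yields the making constant of Wednesday's, 0.0281 /h, and its side constant, 0.0942 /h.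

Now double each input in turn. Doubling m gives 31.2%, doubling s gives 12.0%, and doubling the time gives 21.8%. My own number for Wednesday's is 17.7%, so in this reckoning m is the input to know well, having moved the answer furthest of the three.

The forecast names Wednesday's, with 8.5% for Saturday's, 11.5% for Wednesday's, 2.5% for Friday's and 3% for Thursday's, holding that “a steeply temperature-dependent side route competes”. For Wednesday's it stands lower than my number.

The flasks give 8.16% for Saturday's, 24.9% for Wednesday's, 18.4% for Friday's and 2.88% for Thursday's, with Wednesday's highest.

    free enzyme → unfolded enzyme (k = 3.50 × 10⁻⁴ /h, Ea = 284 kJ/mol)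
    substrate + free enzyme → target + free enzyme, rate k2*[substrate]*[free enzyme]/(1 + ([substrate]/Km2)) (39.0 mM, k = 17000 /M/h, Ea = 47.0 kJ/mol)
    target + free enzyme ⇌ isomer of the product + free enzyme, rate k3*[free enzyme]*[target] forward; the back reaction follows from the equilibrium constant (K = 0.540, k = 55000 /M/h, Ea = 46.0 kJ/mol, ΔH = −75.0 kJ/mol)
    substrate ⇌ dormant form (K = 22.0, k = 0.0590 /h, Ea = 98.0 kJ/mol, ΔH = −11.0 kJ/mol)
    (constants at 37 °C)

Wednesday's ended 7.2 percentage points above my reckoning. I had s at 3.35 times m, whereas substrate passes into dormant form at the start at 1.4 times its passing into target, forward step alone. Carry m to the neighbouring flask, Wednesday's recipe with a quarter of the loading, 0.0025 mol%: m becomes 0.00703 /h, s stays 0.0942 /h, and the reckoning gives 4.88%. That neighbouring flask holds 7.84% of target, with 43% of the substrate left.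

The readings were generated by integration with made-up constants, and the scatter is random.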